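The route rests on cutting the C3a–C4 bond of ring A (C3a–C4–C5–C6–C6a). The precursor is an enantioenriched N-(4-silyloxybutyl) 2,3-dihydroisoxazole (ring B: N1, O2, C3, C3a, C6a) that carries the pyridyloctyl chain on C3 and a (Z)-3-iodoallyl arm on the C6a stereocentre. One intramolecular Heck reaction closes ring A, fixes C3a cis to C6a and leaves C3 trigonal as an exocyclic enol ether. The feature exploited is the endo placement of the C3 substituent, on the same side of ring B as C4 and inside the fold of the bicycle: because C3 is still planar once ring A exists, hydride can be added last from the outer, convex face, which forces the chain inward.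

Key step: step 12

Remark: the alkenyl halide of the cyclisation precursor is carried as the iodide instead of the bromide (same skeleton), so that palladium inserts near room temperature, below the range in which 2,3-dihydroisoxazoles and 5-alkylideneisoxazolidines rearrange through their weak N–O bond; the bicycle locants (N1, O2, C3, C3a, C4–C6, C6a) are used for the corresponding atoms of all earlier intermediates.

Step 1
Reactants: 1 3-methylpyridine; 2 1,8-dibromooctane
Product: 4 3-(9-bromononyl)pyridine, via (pyridin-3-yl)methyllithium 3 (not isolated)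
Conditions: LiN(iPr)2 (1.05 equiv), THF–DMPU, −78 °C; then added to 2 (4 equiv), THF, −78 °C → rt; product kept cold in solution and used promptly in steps 2 and 3
Reagents that add atoms: lithium diisopropylamide, [Li+].CC(C)[N-]C(C)C (its lithium enters 3 only, not 4)
Why: Lateral lithiation of 3-methylpyridine gives the picolyl anion, and its SN2 alkylation by a fourfold excess of the dibromide under inverse addition should stop at monoalkylation; this one batch of bromide supplies both pyridyl side chains.

Step 2
Reactants: 4 3-(9-bromononyl)pyridine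
Product: 5 triphenyl[9-(pyridin-3-yl)nonyl]phosphonium bromide
Conditions: PPh3 (3 equiv), MeCN (concentrated), 80 °C
Reagents that add atoms: triphenylphosphine, c1ccc(cc1)P(c1ccccc1)c1ccccc1
Why: Quaternisation of PPh3 by a primary bromide (Wittig salt formation), with excess phosphine at high concentration outcompeting the pyridine nitrogen for the alkyl bromide.

Step 3
Reactants: 4 3-(9-bromononyl)pyridine
Product: 6 9-(pyridin-3-yl)nonanal
Conditions: Me3NO (anhydrous, 4 equiv), DMSO, rt; aq. NaHCO3 work-up
Reagents that add atoms: trimethylamine N-oxide, C[N+](C)(C)[O-]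
Why: Amine N-oxide oxidation of a primary alkyl bromide (a mild relative of the Kornblum oxidation), in which the N-oxide oxygen displaces bromide by SN2 and the alkoxyammonium salt then loses trimethylamine by base-induced elimination to give the aldehyde; at room temperature the large excess of the strongly nucleophilic N-oxide should outrun quaternisation of the pyridine.

Step 4
Reactants: 6 9-(pyridin-3-yl)nonanal
Product: 7 3-(dec-9-yn-1-yl)pyridine
Conditions: dimethyl (1-diazo-2-oxopropyl)phosphonate (1.3 equiv), K2CO3 (2 equiv), MeOH, 0 °C → rt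
Reagents that add atoms: dimethyl (1-diazo-2-oxopropyl)phosphonate, COP(=O)(OC)C(=[N+]=[N-])C(C)=O
Why: Ohira–Bestmann variant of the Seyferth–Gilbert homologation, in which methanolysis releases the diazomethylphosphonate anion, which adds to the aldehyde, eliminates dimethyl phosphate and, after loss of N2 and 1,2-hydride shift in the alkylidene carbene, gives the terminal alkyne one carbon longer under carbonate conditions that tolerate the enolisable aldehyde and the pyridine.

Step 5
Reactants: 8 (4-bromobutoxy)(tert-butyl)dimethylsilane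
Product: 9 N-{4-[(tert-butyldimethylsilyl)oxy]butyl}hydroxylamine
Conditions: NH2OH (50 wt % in H2O, 15 equiv), EtOH, 60 °C
Reagents that add atoms: hydroxylamine, NO
Why: SN2 N-alkylation of hydroxylamine by a primary bromide, in which the large excess of NH2OH should hold the reaction at the mono-N-alkyl stage while the silyl ether is inert to the weakly basic medium.

Step 6
Reactants: 10 but-3-yn-1-ol
Product: 11 4-iodobut-3-yn-1-ol
Conditions: N-iodosuccinimide (1.1 equiv), AgNO3 (10 mol %), acetone, rt, dark
Reagents that add atoms: N-iodosuccinimide, O=C1CCC(=O)N1I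
Why: Silver-catalysed electrophilic iodination of a terminal alkyne through its silver acetylide, which tolerates the free hydroxyl group.

Step 7
Reactants: 11 4-iodobut-3-yn-1-ol
Product: 12 (3Z)-4-iodobut-3-en-1-ol
Conditions: 2-nitrobenzenesulfonohydrazide (NBSH, 2 equiv), Et3N, THF–iPrOH, rt, dark
Reagents that add atoms: none
Why: Diimide released from NBSH transfers two hydrogens to one face of the iodoalkyne (syn reduction), which should give the Z-iodoalkene without hydrogenolysis of the C–I bond.

Step 8
Reactants: 12 (3Z)-4-iodobut-3-en-1-ol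
Product: 13 (3Z)-4-iodobut-3-enal
Conditions: Dess–Martin periodinane (1.2 equiv), NaHCO3, CH2Cl2, 0 °C; cold aq. Na2S2O3/NaHCO3 wash; dried solution used at once
Reagents that add atoms: none
Why: Dess–Martin oxidation under bicarbonate buffering is neutral and fast, so the β,γ-unsaturated aldehyde should form without moving its double bond into conjugation.

Step 9
Reactants: 13 (3Z)-4-iodobut-3-enal; 9 N-{4-[(tert-butyldimethylsilyl)oxy]butyl}hydroxylamine
Product: 14 (Z)-N-[(3Z)-4-iodobut-3-en-1-ylidene]-4-[(tert-butyldimethylsilyl)oxy]butan-1-amine N-oxide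
Conditions: MgSO4, CH2Cl2, 0 °C → rt; used without chromatography
Reagents that add atoms: none
Why: Condensation of an N-monosubstituted hydroxylamine with an aldehyde gives the Z-aldonitrone under neutral dehydrating conditions, which leave the skipped iodoalkene in place.

Step 10
Reactants: 14 the nitrone; 7 3-(dec-9-yn-1-yl)pyridine
Product: 16 N-{4-[(tert-butyldimethylsilyl)oxy]butyl}-N-[(1Z,4R)-1-iodo-14-(pyridin-3-yl)tetradec-1-en-5-yn-4-yl]hydroxylamine, via methyl[10-(pyridin-3-yl)dec-1-yn-1-yl]zinc 15 (not isolated)
Conditions: 7 (1.5 equiv), Me2Zn (3.5 equiv), toluene, 0 °C → rt; di-tert-butyl (2R,3R)-tartrate (1.0 equiv), 0 °C; then 14, 0 °C; aq. NH4Cl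
Reagents that add atoms: dimethylzinc, C[Zn]C (its atoms enter 15 only, not 16)
Why: Tartrate-mediated asymmetric addition of an alkynylzinc to a nitrone, in which the zinc tartrate template binds the nitrone oxygen and passes the non-basic alkynyl group to one face of C=N; the (R,R)-ester is the antipode expected to give the R centre (C6a), to be confirmed by chiral HPLC on the first batch with the (S,S)-ester as the remedy, and the excess Me2Zn saturates the pyridine.

Step 11
Reactants: 16 the propargylic hydroxylamine
Product: 17 (3R)-2-{4-[(tert-butyldimethylsilyl)oxy]butyl}-3-[(2Z)-3-iodoprop-2-en-1-yl]-5-[8-(pyridin-3-yl)octyl]-2,3-dihydroisoxazole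
Conditions: ZnI2 (20 mol %), DMAP (20 mol %), CH2Cl2, rt; stored cold, used promptly
Reagents that add atoms: none
Why: Zinc-catalysed 5-endo-dig hydroalkoxylation, in which the zinc-bound N–O oxygen adds to the activated alkyne and protonation of the alkenylzinc gives the 2,3-dihydroisoxazole without touching C6a or the iodoalkene.

Step 12
Reactants: 17 the 2,3-dihydroisoxazole
Product: 18 (3aS,6aR)-1-{4-[(tert-butyldimethylsilyl)oxy]butyl}-3-[8-(pyridin-3-yl)octylidene]-3,3a,6,6a-tetrahydro-1H-cyclopenta[c]isoxazole (both alkylidene isomers, which converge later)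
Conditions: Pd(OAc)2 (10 mol %), PPh3 (30 mol %), Ag2CO3 (1.5 equiv), degassed MeCN, 40 °C, dark
Reagents that add atoms: none
Why: Zerovalent palladium (from Pd(OAc)2 and PPh3) inserts into the C–I bond with retention of the Z geometry, Ag2CO3 strips iodide, and the cationic alkenylpalladium adds syn across the C3=C3a enol ether (carbon to C3a, palladium to C3) before syn β-hydride elimination and capture of HI by carbonate; the closest known reaction type is the intramolecular Heck cyclisation of alkenyl halides onto cyclic enol ethers such as dihydrofurans, dihydropyrans and glycals. Ring A (C3a–C4–C5–C6–C6a) closes in the 5-exo-trig mode. The new stereocentre C3a is dictated by C6a, because the three-carbon arm can reach only the face of C3a on which it already stands at C6a, which makes the ring fusion cis. The step needs exo and not endo insertion, secured by the short tether and by C3 being fully substituted, and it needs elimination away from the ring, secured because H3a lies anti to palladium, so that only the side-chain CH2 offers a syn hydrogen and C3 stays trigonal. Palladium sits on the concave face at C3, so a reductive termination would put hydrogen there and give the wrong C3 epimer, which is why C3 is reduced only later from the convex face. The iodide allows a temperature that should spare the N–O bond of both the dihydroisoxazole and the alkylideneisoxazolidine, and the carbonate removes hydridopalladium before it can re-add and move the double bonds.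

Step 13
Reactants: 18 the Heck product
Product: 19 (3aS,6aR)-1-{4-[(tert-butyldimethylsilyl)oxy]butyl}-3-[8-(pyridin-3-yl)octylidene]hexahydro-1H-cyclopenta[c]isoxazole
Conditions: NBSH (3 equiv), Et3N, CH2Cl2, rt
Reagents that add atoms: none
Why: Diimide reduces the strained cis-disubstituted cyclopentene much faster than the trisubstituted exocyclic enol ether, and the basic medium protects that enol ether, so only C4=C5 should be saturated.

Step 14
Reactants: 19 the saturated enol ether
Product: 21 4-{(3S,3aS,6aR)-3-[8-(pyridin-3-yl)octyl]hexahydro-1H-cyclopenta[c]isoxazol-1-yl}butan-1-ol, via silyl ether 20 (not isolated)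
Conditions: Et3SiH (5 equiv), CF3CO2H (20 equiv), CH2Cl2, −20 → 0 °C; then H2O, rt; aq. K2CO3/MeOH work-up
Reagents that add atoms: none
Why: Ionic hydrogenation, in which C-protonation of the enol ether gives the O2=C3 oxocarbenium ion and Et3SiH delivers hydride to C3 from the open convex face of the cis-fused bicycle, so that the chain should end on the concave face cis to C4 (3S), after which aqueous acid cleaves the primary silyl ether in the same flask.

Step 15
Reactants: 21 the alcohol
Product: 22 4-{(3S,3aS,6aR)-3-[8-(pyridin-3-yl)octyl]hexahydro-1H-cyclopenta[c]isoxazol-1-yl}butanal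
Conditions: Dess–Martin periodinane (1.3 equiv), NaHCO3, CH2Cl2, 0 °C → rt
Reagents that add atoms: none
Why: Dess–Martin oxidation of a primary alcohol stops at the aldehyde and leaves the weakly basic N–O nitrogen and the pyridine untouched.

Step 16
Reactants: 22 the aldehyde; 5 triphenyl[9-(pyridin-3-yl)nonyl]phosphonium bromide
Product: 24 (3S,3aS,6aR)-1-[(4Z)-13-(pyridin-3-yl)tridec-4-en-1-yl]-3-[8-(pyridin-3-yl)octyl]hexahydro-1H-cyclopenta[c]isoxazole, via phosphorus ylide 23 (not isolated)
Conditions: 5 (1.5 equiv), KN(SiMe3)2 (1.45 equiv), THF, −78 → 0 °C; then 22, −78 °C → rt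
Reagents that add atoms: none
Why: Wittig olefination with a non-stabilised ylide under lithium-free conditions passes through the kinetically favoured cis-oxaphosphetane and should give the Z-alkene without affecting the three ring stereocentres.

Compound list
1 | 3-methylpyridine | Cc1cccnc1 | starting material
2 | 1,8-dibromooctane | BrCCCCCCCCBr | starting material
3 | (pyridin-3-yl)methyllithium | [Li]Cc1cccnc1 | intermediate
4 | 3-(9-bromononyl)pyridine | BrCCCCCCCCCc1cccnc1 | intermediate
5 | triphenyl[9-(pyridin-3-yl)nonyl]phosphonium bromide | [Br-].c1ccc(cc1)[P+](c1ccccc1)(c1ccccc1)CCCCCCCCCc1cccnc1 | intermediate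
6 | 9-(pyridin-3-yl)nonanal | O=CCCCCCCCCc1cccnc1 | intermediate
7 | 3-(dec-9-yn-1-yl)pyridine | C#CCCCCCCCCc1cccnc1 | intermediate
8 | (4-bromobutoxy)(tert-butyl)dimethylsilane | CC(C)(C)[Si](C)(C)OCCCCBr | starting material
9 | N-{4-[(tert-butyldimethylsilyl)oxy]butyl}hydroxylamine | CC(C)(C)[Si](C)(C)OCCCCNO | intermediate
10 | but-3-yn-1-ol | OCCC#C | starting material
11 | 4-iodobut-3-yn-1-ol | OCCC#CI | intermediate
12 | (3Z)-4-iodobut-3-en-1-ol | OCC/C=C\I | intermediate
13 | (3Z)-4-iodobut-3-enal | O=CC/C=C\I | intermediate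
14 | (Z)-N-[(3Z)-4-iodobut-3-en-1-ylidene]-4-[(tert-butyldimethylsilyl)oxy]butan-1-amine N-oxide | CC(C)(C)[Si](C)(C)OCCCC/[N+]([O-])=C/C/C=C\I | intermediate
15 | methyl[10-(pyridin-3-yl)dec-1-yn-1-yl]zinc | C[Zn]C#CCCCCCCCCc1cccnc1 | intermediate
16 | N-{4-[(tert-butyldimethylsilyl)oxy]butyl}-N-[(1Z,4R)-1-iodo-14-(pyridin-3-yl)tetradec-1-en-5-yn-4-yl]hydroxylamine | CC(C)(C)[Si](C)(C)OCCCCN(O)[C@H](C/C=C\I)C#CCCCCCCCCc1cccnc1 | intermediate
17 | (3R)-2-{4-[(tert-butyldimethylsilyl)oxy]butyl}-3-[(2Z)-3-iodoprop-2-en-1-yl]-5-[8-(pyridin-3-yl)octyl]-2,3-dihydroisoxazole | CC(C)(C)[Si](C)(C)OCCCCN1OC(CCCCCCCCc2cccnc2)=C[C@H]1C/C=C\I | intermediate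
18 | (3aS,6aR)-1-{4-[(tert-butyldimethylsilyl)oxy]butyl}-3-[8-(pyridin-3-yl)octylidene]-3,3a,6,6a-tetrahydro-1H-cyclopenta[c]isoxazole | CC(C)(C)[Si](C)(C)OCCCCN1OC(=CCCCCCCCc2cccnc2)[C@H]2C=CC[C@H]21 | intermediate
19 | (3aS,6aR)-1-{4-[(tert-butyldimethylsilyl)oxy]butyl}-3-[8-(pyridin-3-yl)octylidene]hexahydro-1H-cyclopenta[c]isoxazole | CC(C)(C)[Si](C)(C)OCCCCN1OC(=CCCCCCCCc2cccnc2)[C@H]2CCC[C@H]21 | intermediate
20 | (3S,3aS,6aR)-1-{4-[(tert-butyldimethylsilyl)oxy]butyl}-3-[8-(pyridin-3-yl)octyl]hexahydro-1H-cyclopenta[c]isoxazole | CC(C)(C)[Si](C)(C)OCCCCN1O[C@@H](CCCCCCCCc2cccnc2)[C@H]2CCC[C@H]21 | intermediate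
21 | 4-{(3S,3aS,6aR)-3-[8-(pyridin-3-yl)octyl]hexahydro-1H-cyclopenta[c]isoxazol-1-yl}butan-1-ol | OCCCCN1O[C@@H](CCCCCCCCc2cccnc2)[C@H]2CCC[C@H]21 | intermediate
22 | 4-{(3S,3aS,6aR)-3-[8-(pyridin-3-yl)octyl]hexahydro-1H-cyclopenta[c]isoxazol-1-yl}butanal | O=CCCCN1O[C@@H](CCCCCCCCc2cccnc2)[C@H]2CCC[C@H]21 | intermediate
23 | triphenyl[9-(pyridin-3-yl)nonylidene]-λ5-phosphane | C(=P(c1ccccc1)(c1ccccc1)c1ccccc1)CCCCCCCCc1cccnc1 | intermediate
24 | (3S,3aS,6aR)-1-[(4Z)-13-(pyridin-3-yl)tridec-4-en-1-yl]-3-[8-(pyridin-3-yl)octyl]hexahydro-1H-cyclopenta[c]isoxazole | C(=C/CCCN1O[C@@H](CCCCCCCCc2cccnc2)[C@H]2CCC[C@H]21)/CCCCCCCCc1cccnc1 | target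

Total step count: 16
Longest linear sequence: 11 steps (steps 6 to 16, from 10 to 24)

Steps most likely to fail

Step 12. The risks are insertion in the endo sense at C3, cleavage of the weak N–O bond by palladium or heat, and re-addition of hydridopalladium that would move the double bonds and erase C3a. The fallback gives up the Heck closure and builds both rings at once by an intramolecular nitrone–alkene cycloaddition; it sets out from 5 and 9 and returns at 20. Ylide 23, made from 5 as in step 16, is condensed with methyl 5-oxopentanoate to give methyl (5Z)-14-(pyridin-3-yl)tetradec-5-enoate F1. Reduction with iBu2AlH at −78 °C gives (5Z)-14-(pyridin-3-yl)tetradec-5-enal F2. Condensation with 9 (MgSO4, CH2Cl2) gives (Z)-N-[(5Z)-14-(pyridin-3-yl)tetradec-5-en-1-ylidene]-4-[(tert-butyldimethylsilyl)oxy]butan-1-amine N-oxide F3. Heating in toluene should bring about the fused-mode cycloaddition, which is suprafacial on the Z-alkene and therefore places the C3 chain cis to C4 in a cis-fused bicycle, giving the racemate of 20, rac-(3S,3aS,6aR)-1-{4-[(tert-butyldimethylsilyl)oxy]butyl}-3-[8-(pyridin-3-yl)octyl]hexahydro-1H-cyclopenta[c]isoxazole F4. Preparative chromatography on a chiral stationary phase separates 20, which re-enters at the aqueous-acid desilylation of step 14.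

Step 10. The risks are poor facial selectivity of the zinc-mediated addition, because the pyridine competes for zinc and the nitrone is an aliphatic one, and tautomerisation of the nitrone at its doubly activated CH2 group. The fallback sets the centre with an auxiliary on nitrogen instead of a chiral zinc template; it sets out from 13 and 7 and returns at 16. Aldehyde 13 is condensed with (R)-2-methylpropane-2-sulfinamide (CuSO4, CH2Cl2) to give (R)-N-[(1E,3Z)-4-iodobut-3-en-1-ylidene]-2-methylpropane-2-sulfinamide F5. Alkyne 7 is converted with EtMgBr into bromo[10-(pyridin-3-yl)dec-1-yn-1-yl]magnesium F6. This adds in CH2Cl2 at −78 °C through a magnesium-chelated chair (sulfinyl oxygen on the metal, tert-butyl group equatorial) and should give (R)-N-[(1Z,4R)-1-iodo-14-(pyridin-3-yl)tetradec-1-en-5-yn-4-yl]-2-methylpropane-2-sulfinamide F7. HCl in MeOH removes the auxiliary to give (1Z,4R)-1-iodo-14-(pyridin-3-yl)tetradec-1-en-5-yn-4-amine F8. Monoalkylation with bromide 8 (K2CO3, NaI, MeCN) gives (1Z,4R)-N-{4-[(tert-butyldimethylsilyl)oxy]butyl}-1-iodo-14-(pyridin-3-yl)tetradec-1-en-5-yn-4-amine F9. Oxidation with dibenzoyl peroxide (K2HPO4, DMF) gives O-benzoyl-N-{4-[(tert-butyldimethylsilyl)oxy]butyl}-N-[(1Z,4R)-1-iodo-14-(pyridin-3-yl)tetradec-1-en-5-yn-4-yl]hydroxylamine F10, and methanolysis (K2CO3, MeOH) releases 16.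

Step 14. The risks are slow C-protonation of the enol ether once N1 and the pyridine are protonated, and loss of facial selectivity if the oxocarbenium ion is long-lived. The fallback replaces the proton/hydride sequence by syn addition of hydrogen on a metal surface; it sets out from 19 and returns at 20. Hydrogenation of 19 over palladium on carbon (Pd/C, H2 at 1 atm, EtOAc, rt, stopped at one equivalent of uptake) should add both hydrogens from the convex face and give 20, under mild conditions that normally leave isoxazolidine N–O bonds intact. Compound 20 is then desilylated with aqueous CF3CO2H to 21 as in the second half of step 14.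

Further compounds
F1 | step 12 | methyl (5Z)-14-(pyridin-3-yl)tetradec-5-enoate | COC(=O)CCC/C=C\CCCCCCCCc1cccnc1
F2 | step 12 | (5Z)-14-(pyridin-3-yl)tetradec-5-enal | O=CCCC/C=C\CCCCCCCCc1cccnc1
F3 | step 12 | (Z)-N-[(5Z)-14-(pyridin-3-yl)tetradec-5-en-1-ylidene]-4-[(tert-butyldimethylsilyl)oxy]butan-1-amine N-oxide | CC(C)(C)[Si](C)(C)OCCCC/[N+]([O-])=C/CCC/C=C\CCCCCCCCc1cccnc1
F4 | step 12 | rac-(3S,3aS,6aR)-1-{4-[(tert-butyldimethylsilyl)oxy]butyl}-3-[8-(pyridin-3-yl)octyl]hexahydro-1H-cyclopenta[c]isoxazole (racemate of 20) | CC(C)(C)[Si](C)(C)OCCCCN1O[C@@H](CCCCCCCCc2cccnc2)[C@H]2CCC[C@H]21.CC(C)(C)[Si](C)(C)OCCCCN1O[C@H](CCCCCCCCc2cccnc2)[C@@H]2CCC[C@@H]21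
F5 | step 10 | (R)-N-[(1E,3Z)-4-iodobut-3-en-1-ylidene]-2-methylpropane-2-sulfinamide | CC(C)(C)[S@@](=O)/N=C/C/C=C\I
F6 | step 10 | bromo[10-(pyridin-3-yl)dec-1-yn-1-yl]magnesium | Br[Mg]C#CCCCCCCCCc1cccnc1
F7 | step 10 | (R)-N-[(1Z,4R)-1-iodo-14-(pyridin-3-yl)tetradec-1-en-5-yn-4-yl]-2-methylpropane-2-sulfinamide | CC(C)(C)[S@@](=O)N[C@H](C/C=C\I)C#CCCCCCCCCc1cccnc1
F8 | step 10 | (1Z,4R)-1-iodo-14-(pyridin-3-yl)tetradec-1-en-5-yn-4-amine | N[C@H](C/C=C\I)C#CCCCCCCCCc1cccnc1
F9 | step 10 | (1Z,4R)-N-{4-[(tert-butyldimethylsilyl)oxy]butyl}-1-iodo-14-(pyridin-3-yl)tetradec-1-en-5-yn-4-amine | CC(C)(C)[Si](C)(C)OCCCCN[C@H](C/C=C\I)C#CCCCCCCCCc1cccnc1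
F10 | step 10 | O-benzoyl-N-{4-[(tert-butyldimethylsilyl)oxy]butyl}-N-[(1Z,4R)-1-iodo-14-(pyridin-3-yl)tetradec-1-en-5-yn-4-yl]hydroxylamine | CC(C)(C)[Si](C)(C)OCCCCN(OC(=O)c1ccccc1)[C@H](C/C=C\I)C#CCCCCCCCCc1cccnc1
F0 | step 14 | none | none
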